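## The problem

Briarane numbering is used throughout: ring A is C1, C14, C13, C12, C11, C10; the ten-membered ring is C1–C10; C15 is the methyl on C1, C16 the exocyclic methylene on C5, C17/C18/C19 the lactone CH, its methyl and its carbonyl, and C20 the epoxide methylene on C11. The target 45 is a 6/10/5 tricycle: ring A is trans-fused across C1–C10 to the cyclodecane, which is fused across C7–C8 to a γ-lactone (O7–C19), and C11 carries a spiro-epoxide. Eleven stereocentres must be set: the quaternary C1, C2, the anti chlorohydrin pair C6/C7, the tertiary carbinol C8, C9, C10, C11, C12, C14 and C17. Control can flow outward from a ring A triad: C1/C10/C14 can direct C2 (1,2-induction from C1), C12 (hydride opposite the axial C14 oxygen), C11 (epoxidation directed by the C12 hydroxyl) and C9 (induction from C10), while an enantiopure C17 can fix C8, and C8 in turn C7 and C6. The fragile groups are the 1,1-disubstituted epoxide (acid, halide), the secondary allylic chloride next to the lactone oxygen (reduction, elimination, SN2′), the β-hydroxy lactone (retro-aldol), two exocyclic olefins, and four acetates beside a free tertiary alcohol, which exclude hydride and organometallic reagents once the esters are in place. The ten-membered ring must be closed against transannular strain, best at a bond whose formation also creates stereocentres. The enabling feature is ring A itself: oxygen at C12 and C14, carbon branches at C11 (C20) and C10 (C9), and the quaternary C1 (C2, C15) are the retron of a [4+2] union of a 1,3-dioxygenated diene C14=C13–C12=C11 with an E α-methyl enal C1=C10.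

## Retrosynthesis

**Acetates and epoxide (45 ⇒ 44 ⇒ 43).** The four acetyl C–O bonds and the epoxide oxygen are removed first. Acetates cannot survive the hydride, enolate and Grignard steps needed earlier, and the epoxide is the most acid-sensitive group, so both belong at the very end. Epoxide 44 comes from pentaol 43, whose axial allylic C12 hydroxyl can deliver oxygen to C11=C20 from its own face. The forward steps must epoxidize one of two 1,1-disubstituted olefins and acetylate four secondary hydroxyls beside a tertiary one.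

**Lactone oxidation level (43 ⇒ 42 ⇒ 40).** Pentaol 43 is the desilylated lactone 42, and 42 is taken back to the 1,4-diol 40 (C7 secondary, C19 primary). Carrying C19 as an alcohol means that C17 is not α to a carbonyl and cannot epimerize before the ring is closed. It also allows C7 to be the carbonyl carbon of the small lactone used below. The forward step is a primary-selective oxidation that lactonizes onto O7 only, which is why O9 stays silylated.

**Ten-membered ring at C6–C7 (40 ⇒ 38 ⇒ 37).** Cutting C6–C7 removes the ring and both chlorohydrin stereocentres at once. The precursor is lactol 38, a masked C7 aldehyde that carries a γ-chloroallyl bromide (C16–Br, C5=C6HCl) and comes from lactone 37. The neighbouring cuts were weighed and set aside: C5–C6 would require a separate, hindered chloride substitution at C6, and C2–C3 or C8–C9 would form no stereocentre that the ring could help to control. A lactol is preferred to a free tertiary α-hydroxy aldehyde, which is prone to α-ketol rearrangement. The forward reaction must give the anti chlorohydrin with Felkin–Anh sense at C7 and must not reduce the product's allylic chloride.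

**C8–C9 bond (33/32 ⇒ 25 + 29).** Cutting C8–C9 splits the carbon skeleton into ring A aldehyde 25 and the four-carbon lactone 29, the "inverted" lactone with C7 as carbonyl and C19 as OCH2. Its enolate carbon is C8, so the aldol creates the tertiary carbinol directly, with C9 trans to the C18 methyl. The alternative of adding C17–C19 to a C8 ketone was rejected because the facial bias of such a ketone is not predictable. A closed lithium-enolate transition state would pair the faces wrongly (O8/O9 syn). The forward reaction is therefore a Mukaiyama aldol of ketene acetal 31 through an open transition state, with Felkin–Anh control at C9.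

**Ring A adjustment and C2–C3 bond (25 ⇒ 21 ⇒ 20 ⇒ 19 ⇒ 10 + 17).** Aldehyde 25 comes from ester 23 and, further back, from ketone 21 and enol ether 20. The C12 carbinol is set by hydride delivery opposite the axial C14 silyloxy group. The C11=C20 olefin is held as a C20 phenylselanyl group until after the aldol step (35 ⇐ 33). An oxygen leaving group at C20 was considered and set aside, because base-induced elimination from the C12 ketone would compete with loss of the C14 oxygen, whereas selenoxide elimination is regiospecific. Cutting C2–C3 of 19 gives cycloadduct 10 and Grignard precursor 17, which brings C3–C6 and C16 with the chloroalkene already in place. The addition must favour 2R, which a bulky, non-chelating silyl ether on O14 supports.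

**Ring A by [4+2] (10 ⇒ 2 + 9).** Cutting C1–C14 and C10–C11 reduces 10 to enal ester 2 and diene 9. No other cut of ring A sets the quaternary C1, C10 and C14 in one catalytic, enantioselective step from achiral materials, and it also delivers the handles at C2, C9, C12 and C20. The forward reaction must be regioselective (C11 to C10), endo for the formyl group, and face-selective under catalyst control.

**Building blocks.** Enal 2 is the allylic oxidation product of 1. Diene 9 comes from enone 8, made from selenide 5 (from 3 and 4). Bromide 17 comes from propargyl alcohol 11 through chlorodiene 13, ether 14 and alcohol 16. Lactone 29 comes from the enantiopure lactone 26 through 28.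

## Roads not taken

**Alternative 1:** The cut is C6–C7 together with the O7–C19 lactone bond, in a fully decorated open chain. In the forward direction CrCl2 reduces the C16 allylic bromide of A2, the γ-chloroallylchromium adds through C6 to the C7 aldehyde, and the C7 alkoxide closes the lactone onto the C19 ester to give A1.
- Merits: one operation forms the macrocycle, two stereocentres and the lactone, with three acetates already in place. The endgame is shorter than in the chosen route, which needs a separate oxidation to the lactone and a global desilylation.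
- Weak points: A2 is a tertiary α-hydroxy aldehyde and a β-hydroxy ester at once, prone to α-ketol shift and retro-aldol cleavage. Its acetates forbid the hydride and enolate chemistry needed to build the C7–C9/C17–C19 array. C17 is epimerizable before lactonization. The plan gives no origin for ring A or for absolute configuration.
- Comparison: the chosen route keeps this bond-forming event (step 25) but runs it on lactol 38, where the aldehyde is masked, O8 is silylated and C17 is configurationally safe. What it sets against the shorter endgame of A1 is a sturdier substrate and a defined source for every stereocentre.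

**Alternative 2:** The cuts are C1–C2 and C9–C10, followed by cleavage of C2–C9. Irradiation of ring A enone A4 with the eight-membered enediol bis-silyl ether A5 gives cyclobutane A3, and glycol cleavage merges the four- and eight-membered rings into the cyclodecane.
- Merits: no macrocyclization at all, and C1 and C10 are joined to the medium ring in one convergent step. In ring construction this road is better than the chosen one.
- Weak points: the [2+2] step must bond a β,β-disubstituted enone carbon to a tetrasubstituted olefin, with facial control resting on one silyloxy group. After cleavage C2 and C9 are ketones that need stereoselective reduction inside a medium ring. Ring A arrives with its carbonyl at C11 and no oxygen at C12 and no C20. C8 is a ketal that still needs conversion into the quaternary carbinol and lactone. The C5=C6 olefin still needs chlorination with transposition.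
- Comparison: the chosen plan pays for a late macrocyclization but fixes the whole ring A pattern catalytically and builds C7–C9 by acyclic stereocontrol.

**Alternative 3:** The cut is C3–C4 (formed) against O–C6 (broken). Heating the ring A-fused 2-methyleneoxocane A7 triggers a [3,3] shift to cyclodecenone A6.
- Merits: a chair-like Claisen ring expansion needs no high dilution, gives the olefin geometry predictably and carries the C7/C8 diol through intact. It is probably the most dependable ring closure of all four plans.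
- Weak points: A6 has an endocyclic E C5=C6 olefin with a C16 methyl group, so chlorine must be introduced late with allylic transposition and unproven facial control. C8 is only a secondary carbinol, so the C17–C19 unit and the quaternary centre must be added to a ring ketone. C2 is a ketone. A7 needs a long synthesis (eight-membered lactone, methylenation) that presupposes an enantiopure ring A.
- Comparison: the chosen plan accepts a riskier ring closure in exchange for forming C6–Cl, C7–O and the exocyclic olefin in the same step, and for a short catalytic entry to ring A.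

Key step: step 5

Assumption: the (R)-prolinol-derived oxazaborolidinium ion is taken to expose the enal face that leads to 10 (if the sense is opposite, the (S)-catalyst is used and nothing else changes), and (R)-4-methyldihydrofuran-2(3H)-one 26 is taken as a purchasable enantiopure lactone.

## Route

Step 1
Reactants: 1 methyl 3-methylbut-2-enoate
Product: 2 methyl (E)-3-formylbut-2-enoate
Conditions: SeO2, 1,4-dioxane, reflux
Reagents that add atoms: selenium dioxide, O=[Se]=O
Why: Riley allylic oxidation; the ene reaction and [2,3]-shift take place at the methyl group trans to the ester, which gives the E aldehyde directly.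

Step 2
Reactants: 3 but-3-en-2-one; 4 benzeneselenol
Product: 5 4-(phenylselanyl)butan-2-one
Conditions: Et3N (cat.), CH2Cl2, 0 °C to rt
Reagents that add atoms: none
Why: Conjugate (seleno-Michael) addition of the soft selenol to the enone; the selenide is the latent C11=C20 olefin.

Step 3
Reactants: 5 4-(phenylselanyl)butan-2-one
Product: 8 (E)-1-(tert-butyldimethylsilyloxy)-5-(phenylselanyl)pent-1-en-3-one, via kinetic lithium enolate 6 (not isolated), via lithium hydroxymethylene enolate 7 (not isolated)
Conditions: LiN(i-Pr)2, THF, −78 °C; HCO2CH2CF3, −78 °C; then TBSCl, DMAP (cat.), −78 to 0 °C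
Reagents that add atoms: 2,2,2-trifluoroethyl formate, O=COCC(F)(F)F; tert-butyldimethylsilyl chloride, CC(C)(C)[Si](C)(C)Cl
Why: Kinetic deprotonation at the methyl group (the C3 enolate, which could expel selenolate, is avoided), Claisen-type formylation with the activated formate, and O-silylation at the formyl oxygen; DMAP equilibrates the vinylogous silyl ester to the E isomer by addition–elimination.

Step 4
Reactants: 8 (E)-1-(tert-butyldimethylsilyloxy)-5-(phenylselanyl)pent-1-en-3-one
Product: 9 (1E,3Z)-1,3-bis(tert-butyldimethylsilyloxy)-5-(phenylselanyl)penta-1,3-diene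
Conditions: TBSOTf, Et3N, Et2O, 0 °C
Reagents that add atoms: tert-butyldimethylsilyl triflate, CC(C)(C)[Si](C)(C)OS(=O)(=O)C(F)(F)F
Why: Soft enolization toward the only α-CH2 gives the 2-silyloxy diene; the Z enol ether (silyloxy cis to CH2SePh) is the usual outcome for α-CH2R ketones and places C20 on the outside of the diene.

Step 5
Reactants: 2 methyl (E)-3-formylbut-2-enoate; 9 (1E,3Z)-1,3-bis(tert-butyldimethylsilyloxy)-5-(phenylselanyl)penta-1,3-diene
Product: 10 methyl (1S,2S,5S,6R)-3,5-bis(tert-butyldimethylsilyloxy)-6-formyl-6-methyl-2-[(phenylselanyl)methyl]cyclohex-3-ene-1-carboxylate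
Conditions: (R)-3,3-diphenyl-1-(2-methylphenyl)tetrahydro-1H,3H-pyrrolo[1,2-c][1,3,2]oxazaborole protonated by Tf2NH (20 mol %), CH2Cl2, −78 °C
Reagents that add atoms: none
Why: Lewis acid-catalysed normal-demand Diels–Alder reaction: the oxazaborolidinium ion binds the formyl oxygen of 2 (the more basic carbonyl, formyl C–H against the ring oxygen), lowers the LUMO and puts its largest coefficient on C10. The nucleophilic terminus C11 of 9 therefore bonds first to C10 and C14 then to C1, in a concerted, asynchronous [4+2] closure of six-membered ring A. The closest known reaction type is the oxazaborolidinium-catalysed cycloaddition of α-substituted acroleins with 2-silyloxy and 1-oxy-3-silyloxy dienes. C1/C10: suprafacial addition to the E olefin keeps the formyl and ester groups trans. C14 relative to C1: the boron-bound formyl group lies endo, so the outside silyloxy group at C14 ends cis to C2. C11: the 3Z geometry puts CH2SePh outside and hence cis to O14 (this centre is erased in step 21). Absolute configuration: the aryl groups of the catalyst shield one face of the s-trans enal. The step needs formyl-directed regiochemistry, endo-formyl over endo-ester, and C=C over C=O addition; single-point binding at the formyl group and the doubly activated olefin secure these.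

Step 6
Reactants: 11 prop-2-yn-1-ol
Product: 13 (Z)-2-(chloromethylidene)but-3-en-1-ol, via alkenylmagnesium chelate 12 (not isolated)
Conditions: CH2=CHMgBr (2.3 equiv), CuI (10 mol %), THF, −20 °C to rt; then N-chlorosuccinimide, −40 °C
Reagents that add atoms: vinylmagnesium bromide, C=C[Mg]Br; N-chlorosuccinimide, O=C1CCC(=O)N1Cl
Why: Copper-catalysed anti-carbomagnesiation of the propargylic alkoxide puts vinyl on the internal carbon and magnesium cis to the CH2O group in a five-membered chelate; chlorination of the alkenyl Grignard reagent proceeds with retention.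

Step 7
Reactants: 13 (Z)-2-(chloromethylidene)but-3-en-1-ol
Product: 14 1-({[(2Z)-2-(chloromethylidene)but-3-en-1-yl]oxy}methyl)-4-methoxybenzene
Conditions: NaH, 4-MeOC6H4CH2Cl, n-Bu4NI (cat.), THF/DMF, 0 °C to rt
Reagents that add atoms: 4-methoxybenzyl chloride, COc1ccc(CCl)cc1
Why: Williamson etherification; PMB is the one group in the route that is later removed oxidatively.

Step 8
Reactants: 14 1-({[(2Z)-2-(chloromethylidene)but-3-en-1-yl]oxy}methyl)-4-methoxybenzene
Product: 16 (3Z)-4-chloro-3-{[(4-methoxybenzyl)oxy]methyl}but-3-en-1-ol, via B-alkyl-9-borabicyclononane 15 (not isolated)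
Conditions: 9-BBN, THF, 0 °C to rt; then NaOH, H2O2, 0 °C
Reagents that add atoms: hydrogen peroxide, OO
Why: Hydroboration–oxidation; 9-BBN adds to the terminal vinyl carbon, while the trisubstituted, chlorine-deactivated olefin is far less reactive.

Step 9
Reactants: 16 (3Z)-4-chloro-3-{[(4-methoxybenzyl)oxy]methyl}but-3-en-1-ol
Product: 17 1-({[(2Z)-4-bromo-2-(chloromethylidene)butyl]oxy}methyl)-4-methoxybenzene
Conditions: CBr4, PPh3, CH2Cl2, 0 °C
Reagents that add atoms: carbon tetrabromide, BrC(Br)(Br)Br
Why: Appel bromination of the primary alcohol under neutral conditions.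

Step 10
Reactants: 10 ring A cycloadduct (as named in step 5); 17 1-({[(2Z)-4-bromo-2-(chloromethylidene)butyl]oxy}methyl)-4-methoxybenzene
Product: 19 (2R)-C2 carbinol of the ring A ester (C2–C6/C16 arm attached), via Grignard reagent 18 (not isolated)
Conditions: 17, Mg, THF, rt; then 10, THF, −78 to −40 °C; aqueous NH4Cl at −78 °C
Reagents that add atoms: none
Why: Grignard addition to the non-enolizable neopentyl aldehyde is faster than attack on the hindered ester. Felkin–Anh control from the quaternary C1: the nucleophile enters anti to C14, whose bulky, non-chelating silyloxy group is cis to the formyl group, and passes the methyl group, giving 2R. The cold quench keeps the C2 alkoxide from lactonizing onto C9.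

Step 11
Reactants: 19 (2R)-C2 carbinol
Product: 20 C2 tert-butyldimethylsilyl ether
Conditions: TBSOTf, 2,6-lutidine, CH2Cl2, −78 to 0 °C
Reagents that add atoms: tert-butyldimethylsilyl triflate, CC(C)(C)[Si](C)(C)OS(=O)(=O)C(F)(F)F
Why: Silyl triflate silylation of the hindered secondary alcohol; O2 must be masked before C9 becomes an aldehyde, which a free C2 hydroxyl would trap as a lactol.

Step 12
Reactants: 20 C2 tert-butyldimethylsilyl ether
Product: 21 C12 ketone
Conditions: n-Bu4NF, AcOH, THF, −78 to −20 °C
Reagents that add atoms: none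
Why: Fluoride cleaves the silyl enol ether much faster than the alkyl silyl ethers; acetic acid protonates the enolate at once and suppresses β-elimination of the C14 silyloxy and C20 selanyl groups.

Step 13
Reactants: 21 C12 ketone
Product: 22 (12R)-C12 alcohol
Conditions: LiBH(s-Bu)3, THF, −78 °C
Reagents that add atoms: none
Why: Bulky hydride reduction; ring A adopts the chair with C15 and the C14 silyloxy group axial and both large arms equatorial, so the axial trajectory at C12 is blocked by the syn-axial C14 oxygen and hydride enters equatorially, giving the axial alcohol cis to O14. The ester is inert at this temperature.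

Step 14
Reactants: 22 (12R)-C12 alcohol
Product: 23 C12 triethylsilyl ether
Conditions: Et3SiOTf, 2,6-lutidine, CH2Cl2, −78 °C
Reagents that add atoms: triethylsilyl triflate, CC[Si](CC)(CC)OS(=O)(=O)C(F)(F)F
Why: Silyl triflate silylation of the axial secondary alcohol.

Step 15
Reactants: 23 C12 triethylsilyl ether
Product: 24 C9 primary alcohol
Conditions: i-Bu2AlH, CH2Cl2, −78 to 0 °C
Reagents that add atoms: none
Why: Aluminium hydride reduction of the methyl ester; silyl ethers, selenide, PMB ether and chloroalkene are inert.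

Step 16
Reactants: 24 C9 primary alcohol
Product: 25 C9 aldehyde
Conditions: SO3·pyridine, DMSO, i-Pr2NEt, CH2Cl2, 0 °C
Reagents that add atoms: none
Why: Parikh–Doering oxidation, chosen because activated DMSO leaves the selenide untouched; C10 does not epimerize since the formyl group is already equatorial and trans to C2.

Step 17
Reactants: 26 (R)-4-methyldihydrofuran-2(3H)-one
Product: 28 (3R,4S)-3-hydroxy-4-methyldihydrofuran-2(3H)-one, via sodium enolate 27 (not isolated)
Conditions: NaN(SiMe3)2, THF, −78 °C; then 2-(phenylsulfonyl)-3-phenyloxaziridine, −78 °C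
Reagents that add atoms: 2-(phenylsulfonyl)-3-phenyloxaziridine, O=S(=O)(c1ccccc1)N1OC1c1ccccc1
Why: Enolate hydroxylation with an N-sulfonyloxaziridine; oxygen is delivered anti to the C4 methyl group (this centre is planarized again in step 19, so its configuration is immaterial).

Step 18
Reactants: 28 (3R,4S)-3-hydroxy-4-methyldihydrofuran-2(3H)-one
Product: 29 (3R,4S)-4-methyl-3-(triethylsilyloxy)dihydrofuran-2(3H)-one
Conditions: Et3SiCl, imidazole, DMF, 0 °C to rt
Reagents that add atoms: triethylsilyl chloride, CC[Si](Cl)(CC)CC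
Why: Standard silylation of a secondary alcohol.

Step 19
Reactants: 25 C9 aldehyde; 29 (3R,4S)-4-methyl-3-(triethylsilyloxy)dihydrofuran-2(3H)-one
Product: 32 (8R,9R)-aldol adduct, via lithium enolate 30 (not isolated), via silyl ketene acetal 31 (not isolated)
Conditions: 29, LiN(i-Pr)2, Me3SiCl, THF, −78 °C; then 25, BF3·OEt2, CH2Cl2, −78 °C
Reagents that add atoms: none
Why: Mukaiyama aldol addition through an open transition state, in which each partner follows its own facial bias: the BF3-bound aldehyde reacts on its Felkin–Anh face (nucleophile anti to the quaternary C1), giving 9R, and ketene acetal 31 reacts anti to the C18 methyl group, giving the quaternary C8 with C9 trans to C18. A closed lithium-enolate chair would pair the faces the other way (O8 and O9 syn), which is why the Lewis acid variant is used.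

Step 20
Reactants: 32 (8R,9R)-aldol adduct
Product: 33 C9 triethylsilyl ether
Conditions: Et3SiOTf, 2,6-lutidine, CH2Cl2, −78 to 0 °C
Reagents that add atoms: triethylsilyl triflate, CC[Si](CC)(CC)OS(=O)(=O)C(F)(F)F
Why: Silyl triflate silylation of the hindered carbinol, which also removes the retro-aldol pathway; any O8-to-O9 silyl shift converges on the same bis-silyl ether.

Step 21
Reactants: 33 C9 triethylsilyl ether
Product: 35 C11=C20 exocyclic olefin, via selenoxide 34 (not isolated)
Conditions: H2O2 (30 % aq), pyridine, CH2Cl2, 0 °C to rt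
Reagents that add atoms: none
Why: Selenide oxidation and selenoxide syn-elimination; C11–H is the only β-hydrogen, so the exocyclic olefin forms regiospecifically without touching the C14 oxygen.

Step 22
Reactants: 35 C11=C20 exocyclic olefin
Product: 36 C16 allylic alcohol
Conditions: DDQ, CH2Cl2/pH 7 buffer, 0 °C
Reagents that add atoms: none
Why: Oxidative PMB ether cleavage; silyl ethers, the chloroalkene and the 1,1-disubstituted olefin are inert.

Step 23
Reactants: 36 C16 allylic alcohol
Product: 37 C16 allylic bromide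
Conditions: CBr4, PPh3, 2,6-lutidine, CH2Cl2, −20 °C
Reagents that add atoms: carbon tetrabromide, BrC(Br)(Br)Br
Why: Appel bromination at the primary allylic carbon; SN2′ attack is disfavoured because it would place bromine on the chlorinated carbon.

Step 24
Reactants: 37 C16 allylic bromide
Product: 38 C7 lactol
Conditions: i-Bu2AlH, toluene, −78 °C
Reagents that add atoms: none
Why: Partial reduction of the γ-lactone to the lactol through the stable tetrahedral aluminate; the allylic bromide is not reduced at this temperature.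

Step 25
Reactants: 38 C7 lactol
Product: 40 macrocyclic chlorohydrin diol, via allylchromium dichloride 39 (not isolated)
Conditions: CrCl2 (4 equiv), THF (2 mM, slow addition), rt
Reagents that add atoms: none
Why: Intramolecular Nozaki–Hiyama allylation: CrCl2 (divalent chromium) inserts into the C16–Br bond and the allylchromium adds through its chlorine-bearing γ-carbon C6 to the aldehyde released from the lactol. The precedents are the intermolecular chromium-mediated γ-chloroallylation of aldehydes and chromium-mediated closures of ten-membered carbocycles. C7 is set by Felkin–Anh addition anti to the C8 silyloxy group and past the smaller C17 arm (7R); C6 is set by the chair transition state with chlorine pseudo-equatorial after E/Z equilibration of the allylchromium (anti chlorohydrin, 6S).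

Step 26
Reactants: 40 macrocyclic chlorohydrin diol
Product: 42 γ-lactone, via macrocyclic lactol 41 (not isolated)
Conditions: TEMPO (20 mol %), PhI(OAc)2, CH2Cl2, rt
Reagents that add atoms: none
Why: Nitroxyl-catalysed oxidation selective for the primary C19 alcohol; the hydroxy aldehyde closes onto the C7 hydroxyl and the lactol is oxidized to the lactone. O9 is silylated, so only O7 can lactonize.

Step 27
Reactants: 42 γ-lactone
Product: 43 pentaol
Conditions: HF·pyridine, pyridine, THF, 0 °C to rt
Reagents that add atoms: none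
Why: Global desilylation under buffered fluoride; lactone, allylic chloride and olefins tolerate it, and it is done before the epoxide exists.

Step 28
Reactants: 43 pentaol
Product: 44 (11R)-11,20-epoxide
Conditions: VO(acac)2 (5 mol %), t-BuOOH, CH2Cl2, 0 °C
Reagents that add atoms: tert-butyl hydroperoxide, CC(C)(C)OO
Why: Vanadium-catalysed hydroxyl-directed epoxidation; the axial allylic C12 hydroxyl delivers oxygen to C11=C20 from its own face. Allylic delivery is much faster than homoallylic or bishomoallylic delivery, and the C5=C16 olefin is deactivated by the allylic chlorine.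

Step 29
Reactants: 44 (11R)-11,20-epoxide
Product: 45 CNP0349227.4
Conditions: Ac2O, pyridine, DMAP (cat.), CH2Cl2, 0 °C to rt
Reagents that add atoms: acetic anhydride, CC(=O)OC(C)=O
Why: Acetylation of the four secondary hydroxyls; the hindered tertiary C8 hydroxyl stays free under these mild conditions.

## Compound list

Abbreviations: TBS = tert-butyldimethylsilyl, TES = triethylsilyl, PMB = 4-methoxybenzyl. Locants in names from 19 on are briarane locants, and configurations are those of the SMILES.

1 | methyl 3-methylbut-2-enoate | COC(=O)C=C(C)C | starting material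
2 | methyl (E)-3-formylbut-2-enoate | O=C/C(C)=C/C(=O)OC | intermediate
3 | but-3-en-2-one | CC(=O)C=C | starting material
4 | benzeneselenol | [SeH]c1ccccc1 | starting material
5 | 4-(phenylselanyl)butan-2-one | CC(=O)CC[Se]c1ccccc1 | intermediate
6 | lithium 4-(phenylselanyl)but-1-en-2-olate | [Li+].[O-]C(=C)CC[Se]c1ccccc1 | intermediate
7 | lithium (Z)-3-oxo-5-(phenylselanyl)pent-1-en-1-olate | [Li+].[O-]/C=C\C(=O)CC[Se]c1ccccc1 | intermediate
8 | (E)-1-(tert-butyldimethylsilyloxy)-5-(phenylselanyl)pent-1-en-3-one | CC(C)(C)[Si](C)(C)O/C=C/C(=O)CC[Se]c1ccccc1 | intermediate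
9 | (1E,3Z)-1,3-bis(tert-butyldimethylsilyloxy)-5-(phenylselanyl)penta-1,3-diene | CC(C)(C)[Si](C)(C)O/C=C/C(O[Si](C)(C)C(C)(C)C)=C/C[Se]c1ccccc1 | intermediate
10 | methyl (1S,2S,5S,6R)-3,5-bis(tert-butyldimethylsilyloxy)-6-formyl-6-methyl-2-[(phenylselanyl)methyl]cyclohex-3-ene-1-carboxylate (ring A: C2 formyl, C9 ester, C12 silyl enol ether, 14-OTBS, 20-SePh) | O=C[C@@]1(C)[C@@H](O[Si](C)(C)C(C)(C)C)C=C(O[Si](C)(C)C(C)(C)C)[C@@H](C[Se]c2ccccc2)[C@@H]1C(=O)OC | intermediate
11 | prop-2-yn-1-ol | C#CCO | starting material
12 | bromomagnesium (Z)-2-[(bromomagnesio)methylidene]but-3-en-1-olate | Br[Mg]/C=C(\CO[Mg]Br)C=C | intermediate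
13 | (Z)-2-(chloromethylidene)but-3-en-1-ol | Cl/C=C(\CO)C=C | intermediate
14 | 1-({[(2Z)-2-(chloromethylidene)but-3-en-1-yl]oxy}methyl)-4-methoxybenzene | Cl/C=C(\COCc1ccc(OC)cc1)C=C | intermediate
15 | 9-[(3Z)-4-chloro-3-{[(4-methoxybenzyl)oxy]methyl}but-3-en-1-yl]-9-borabicyclo[3.3.1]nonane | Cl/C=C(\COCc1ccc(OC)cc1)CCB1C2CCCC1CCC2 | intermediate
16 | (3Z)-4-chloro-3-{[(4-methoxybenzyl)oxy]methyl}but-3-en-1-ol | Cl/C=C(\COCc1ccc(OC)cc1)CCO | intermediate
17 | 1-({[(2Z)-4-bromo-2-(chloromethylidene)butyl]oxy}methyl)-4-methoxybenzene | Cl/C=C(\COCc1ccc(OC)cc1)CCBr | intermediate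
18 | [(3Z)-4-chloro-3-{[(4-methoxybenzyl)oxy]methyl}but-3-en-1-yl]magnesium bromide | Cl/C=C(\COCc1ccc(OC)cc1)CC[Mg]Br | intermediate
19 | ring A methyl ester with (2R)-2-hydroxy arm: 12-OTBS enol ether (C12=C13), 14-OTBS, 20-SePh, (5Z)-6-chloro-5-ene, 16-OPMB | Cl/C=C(\COCc1ccc(OC)cc1)CC[C@@H](O)[C@@]1(C)[C@@H](O[Si](C)(C)C(C)(C)C)C=C(O[Si](C)(C)C(C)(C)C)[C@@H](C[Se]c2ccccc2)[C@@H]1C(=O)OC | intermediate
20 | 2-O-TBS ether of 19 | Cl/C=C(\COCc1ccc(OC)cc1)CC[C@@H](O[Si](C)(C)C(C)(C)C)[C@@]1(C)[C@@H](O[Si](C)(C)C(C)(C)C)C=C(O[Si](C)(C)C(C)(C)C)[C@@H](C[Se]c2ccccc2)[C@@H]1C(=O)OC | intermediate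
21 | C12 ketone: 2,14-bis-OTBS, 20-SePh, C9 methyl ester | Cl/C=C(\COCc1ccc(OC)cc1)CC[C@@H](O[Si](C)(C)C(C)(C)C)[C@@]1(C)[C@@H](O[Si](C)(C)C(C)(C)C)CC(=O)[C@@H](C[Se]c2ccccc2)[C@@H]1C(=O)OC | intermediate
22 | (12R)-12-hydroxy compound (12-OH cis to 14-OTBS) | Cl/C=C(\COCc1ccc(OC)cc1)CC[C@@H](O[Si](C)(C)C(C)(C)C)[C@@]1(C)[C@@H](O[Si](C)(C)C(C)(C)C)C[C@@H](O)[C@@H](C[Se]c2ccccc2)[C@@H]1C(=O)OC | intermediate
23 | 12-O-TES ether of 22 | Cl/C=C(\COCc1ccc(OC)cc1)CC[C@@H](O[Si](C)(C)C(C)(C)C)[C@@]1(C)[C@@H](O[Si](C)(C)C(C)(C)C)C[C@@H](O[Si](CC)(CC)CC)[C@@H](C[Se]c2ccccc2)[C@@H]1C(=O)OC | intermediate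
24 | C9 primary alcohol (CH2OH on C10) | Cl/C=C(\COCc1ccc(OC)cc1)CC[C@@H](O[Si](C)(C)C(C)(C)C)[C@@]1(C)[C@@H](O[Si](C)(C)C(C)(C)C)C[C@@H](O[Si](CC)(CC)CC)[C@@H](C[Se]c2ccccc2)[C@@H]1CO | intermediate
25 | C9 aldehyde (CHO on C10) | Cl/C=C(\COCc1ccc(OC)cc1)CC[C@@H](O[Si](C)(C)C(C)(C)C)[C@@]1(C)[C@@H](O[Si](C)(C)C(C)(C)C)C[C@@H](O[Si](CC)(CC)CC)[C@@H](C[Se]c2ccccc2)[C@@H]1C=O | intermediate
26 | (R)-4-methyldihydrofuran-2(3H)-one | C[C@H]1COC(=O)C1 | starting material
27 | sodium (R)-4-methyl-4,5-dihydrofuran-2-olate | [Na+].C[C@H]1COC([O-])=C1 | intermediate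
28 | (3R,4S)-3-hydroxy-4-methyldihydrofuran-2(3H)-one | C[C@H]1COC(=O)[C@@H]1O | intermediate
29 | (3R,4S)-4-methyl-3-(triethylsilyloxy)dihydrofuran-2(3H)-one | C[C@H]1COC(=O)[C@@H]1O[Si](CC)(CC)CC | intermediate
30 | lithium (S)-4-methyl-3-(triethylsilyloxy)-4,5-dihydrofuran-2-olate | [Li+].C[C@H]1COC([O-])=C1O[Si](CC)(CC)CC | intermediate
31 | (S)-4-methyl-3-(triethylsilyloxy)-2-(trimethylsilyloxy)-4,5-dihydrofuran | C[C@H]1COC(O[Si](C)(C)C)=C1O[Si](CC)(CC)CC | intermediate
32 | aldol adduct: (9R)-9-hydroxy, (8R)-8-OTES, lactone C7(=O)–O–C19H2 with 17-methyl trans to C9; ring A as in 25 | Cl/C=C(\COCc1ccc(OC)cc1)CC[C@@H](O[Si](C)(C)C(C)(C)C)[C@@]1(C)[C@@H](O[Si](C)(C)C(C)(C)C)C[C@@H](O[Si](CC)(CC)CC)[C@@H](C[Se]c2ccccc2)[C@@H]1[C@@H](O)[C@]2(O[Si](CC)(CC)CC)[C@@H](C)COC2=O | intermediate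
33 | 9-O-TES ether of 32 | Cl/C=C(\COCc1ccc(OC)cc1)CC[C@@H](O[Si](C)(C)C(C)(C)C)[C@@]1(C)[C@@H](O[Si](C)(C)C(C)(C)C)C[C@@H](O[Si](CC)(CC)CC)[C@@H](C[Se]c2ccccc2)[C@@H]1[C@@H](O[Si](CC)(CC)CC)[C@]2(O[Si](CC)(CC)CC)[C@@H](C)COC2=O | intermediate
34 | C20 phenylselenoxide of 33 | Cl/C=C(\COCc1ccc(OC)cc1)CC[C@@H](O[Si](C)(C)C(C)(C)C)[C@@]1(C)[C@@H](O[Si](C)(C)C(C)(C)C)C[C@@H](O[Si](CC)(CC)CC)[C@@H](C[Se](=O)c2ccccc2)[C@@H]1[C@@H](O[Si](CC)(CC)CC)[C@]2(O[Si](CC)(CC)CC)[C@@H](C)COC2=O | intermediate
35 | C11=C20 exocyclic olefin: 2,14-bis-OTBS, 8,9,12-tris-OTES, 16-OPMB, lactone C7(=O)–O–C19H2 | Cl/C=C(\COCc1ccc(OC)cc1)CC[C@@H](O[Si](C)(C)C(C)(C)C)[C@@]1(C)[C@@H](O[Si](C)(C)C(C)(C)C)C[C@@H](O[Si](CC)(CC)CC)C(=C)[C@@H]1[C@@H](O[Si](CC)(CC)CC)[C@]2(O[Si](CC)(CC)CC)[C@@H](C)COC2=O | intermediate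
36 | C16 allylic alcohol from 35 | Cl/C=C(\CO)CC[C@@H](O[Si](C)(C)C(C)(C)C)[C@@]1(C)[C@@H](O[Si](C)(C)C(C)(C)C)C[C@@H](O[Si](CC)(CC)CC)C(=C)[C@@H]1[C@@H](O[Si](CC)(CC)CC)[C@]2(O[Si](CC)(CC)CC)[C@@H](C)COC2=O | intermediate
37 | C16 allylic bromide, (5Z)-6-chloro-5-ene | Cl/C=C(\CBr)CC[C@@H](O[Si](C)(C)C(C)(C)C)[C@@]1(C)[C@@H](O[Si](C)(C)C(C)(C)C)C[C@@H](O[Si](CC)(CC)CC)C(=C)[C@@H]1[C@@H](O[Si](CC)(CC)CC)[C@]2(O[Si](CC)(CC)CC)[C@@H](C)COC2=O | intermediate
38 | C7 lactol of 37 (both anomers) | Cl/C=C(\CBr)CC[C@@H](O[Si](C)(C)C(C)(C)C)[C@@]1(C)[C@@H](O[Si](C)(C)C(C)(C)C)C[C@@H](O[Si](CC)(CC)CC)C(=C)[C@@H]1[C@@H](O[Si](CC)(CC)CC)[C@]2(O[Si](CC)(CC)CC)[C@@H](C)COC2O | intermediate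
39 | C16 allylchromium dichloride (trivalent chromium) from 38 | Cl/C=C(\C[Cr](Cl)Cl)CC[C@@H](O[Si](C)(C)C(C)(C)C)[C@@]1(C)[C@@H](O[Si](C)(C)C(C)(C)C)C[C@@H](O[Si](CC)(CC)CC)C(=C)[C@@H]1[C@@H](O[Si](CC)(CC)CC)[C@]2(O[Si](CC)(CC)CC)[C@@H](C)COC2O | intermediate
40 | macrocyclic diol: (6S)-6-chloro, (7R)-7-hydroxy, 5(16)-ene, 19-hydroxy, 2,14-bis-OTBS, 8,9,12-tris-OTES, 11(20)-ene | C=C1CC[C@@H](O[Si](C)(C)C(C)(C)C)[C@@]2(C)[C@@H](O[Si](C)(C)C(C)(C)C)C[C@@H](O[Si](CC)(CC)CC)C(=C)[C@@H]2[C@@H](O[Si](CC)(CC)CC)[C@](O[Si](CC)(CC)CC)([C@@H](C)CO)[C@@H](O)[C@H]1Cl | intermediate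
41 | macrocyclic C19 lactol (O7–C19 hemiacetal) | C=C1CC[C@@H](O[Si](C)(C)C(C)(C)C)[C@@]2(C)[C@@H](O[Si](C)(C)C(C)(C)C)C[C@@H](O[Si](CC)(CC)CC)C(=C)[C@@H]2[C@@H](O[Si](CC)(CC)CC)[C@]2(O[Si](CC)(CC)CC)[C@@H](C)C(O)O[C@H]2[C@H]1Cl | intermediate
42 | persilylated γ-lactone (O7–C19=O): 2,14-bis-OTBS, 8,9,12-tris-OTES | C=C1CC[C@@H](O[Si](C)(C)C(C)(C)C)[C@@]2(C)[C@@H](O[Si](C)(C)C(C)(C)C)C[C@@H](O[Si](CC)(CC)CC)C(=C)[C@@H]2[C@@H](O[Si](CC)(CC)CC)[C@]2(O[Si](CC)(CC)CC)[C@@H](C)C(=O)O[C@H]2[C@H]1Cl | intermediate
43 | pentaol: 2,8,9,12,14-pentahydroxy-6-chloro-5(16),11(20)-diene lactone | C=C1CC[C@@H](O)[C@@]2(C)[C@@H](O)C[C@@H](O)C(=C)[C@@H]2[C@@H](O)[C@]2(O)[C@@H](C)C(=O)O[C@H]2[C@H]1Cl | intermediate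
44 | (11R)-11,20-epoxy pentaol | C=C1CC[C@@H](O)[C@@]2(C)[C@@H](O)C[C@@H](O)[C@]3(CO3)[C@@H]2[C@@H](O)[C@]2(O)[C@@H](C)C(=O)O[C@H]2[C@H]1Cl | intermediate
45 | CNP0349227.4: (1S,2R,6S,7R,8R,9R,10S,11R,12R,14S,17R)-2,9,12,14-tetraacetoxy-6-chloro-11,20-epoxy-8-hydroxybriar-5(16)-ene γ-lactone (O7–C19) | C=C1CC[C@@H](OC(C)=O)[C@@]2(C)[C@@H](OC(C)=O)C[C@@H](OC(C)=O)[C@]3(CO3)[C@@H]2[C@@H](OC(C)=O)[C@]2(O)[C@@H](C)C(=O)O[C@H]2[C@H]1Cl | target

## Step count and uncertain steps

Total step count: 29. Longest linear sequence: 22 steps (steps 2–5, 10–16 and 19–29).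

**Step 25 (ring closure).** The aldehyde is available only as the minor open form of a hindered lactol, so the ring closure may be slow at high dilution. The allylchromium can then be protonated, and excess CrCl2 can reduce the allylic chloride of the product with loss of the C7 oxygen; facial selectivity may also erode. The fallback unmasks a true aldehyde before cyclization. It sets out from 38: NaBH4 (THF/MeOH, −20 °C) reduces the lactol to the 1,4-diol F1; acetyl chloride with 2,4,6-collidine at −78 °C acetylates the less hindered C19 hydroxyl to give the monoacetate F2; Dess–Martin periodinane oxidizes the neopentyl C7 alcohol to the α-silyloxy aldehyde F3; CrCl2 then closes the ring to the macrocyclic acetate F4; reductive removal of the acetate with i-Bu2AlH at −78 °C (base is avoided, because it would close the chlorohydrin to an epoxide) returns to the route at 40.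

**Step 5 (key step).** The strongly Lewis acidic catalyst may divert the electron-rich diene into silyl transfer and stepwise Mukaiyama–Michael addition or into addition across the formyl C=O. The ester may also compete for the endo position, which would erode diastereo- and enantioselectivity. The fallback gives up catalyst control in favour of resolution. It sets out from 2 and 9: Me2AlCl-promoted cycloaddition gives racemic material, that is 10 together with its enantiomer F5; condensation with (1R,2R)-N,N′-dimethyl-1,2-diphenylethane-1,2-diamine (molecular sieves, Et2O) gives the diastereomeric imidazolidines F6 (from 10) and F7 (from F5), which are separated by chromatography; hydrolysis of F6 in a pH 5 buffer/Et2O two-phase system returns to the route at 10.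

**Step 19 (aldol).** Bond formation between two congested centres may stall, and the open transition state may not transmit both facial preferences, giving poor selectivity at C9.

**Step 10 (Grignard addition).** Facial selectivity at the neopentyl aldehyde may be low because two ring carbons of similar size flank C1, and the C2 alkoxide may lactonize onto C9. The fallback sets C2 by reagent control. It sets out from 19 (as the mixture at C2): Parikh–Doering oxidation gives the C2 ketone F8; Corey–Bakshi–Shibata reduction with (S)-1-methyl-3,3-diphenyltetrahydro-1H,3H-pyrrolo[1,2-c][1,3,2]oxazaborole and catecholborane in toluene at −78 °C (the quaternary C1 as the large group) returns to the route at 19.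

**Step 28 (epoxidation).** Several free hydroxyls can bind vanadium, so conversion may be low and the homoallylic C9 hydroxyl may compete with the C12 hydroxyl in directing the oxidant. The fallback replaces hydroxyl direction by steric approach control. It sets out from 43: Ac2O/pyridine gives the tetraacetate F9; dimethyldioxirane in acetone at 0 °C epoxidizes the more electron-rich C11=C20 olefin from the face opposite the axial C15 methyl group, returning to the route at 45.

## Further compounds

F1 | step 25 | 1,4-diol from reduction of lactol 38 (C7 and C19 primary alcohols, allylic bromide retained) | Cl/C=C(\CBr)CC[C@@H](O[Si](C)(C)C(C)(C)C)[C@@]1(C)[C@@H](O[Si](C)(C)C(C)(C)C)C[C@@H](O[Si](CC)(CC)CC)C(=C)[C@@H]1[C@@H](O[Si](CC)(CC)CC)[C@@](O[Si](CC)(CC)CC)(CO)[C@@H](C)CO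
F2 | step 25 | C19 monoacetate of F1 | Cl/C=C(\CBr)CC[C@@H](O[Si](C)(C)C(C)(C)C)[C@@]1(C)[C@@H](O[Si](C)(C)C(C)(C)C)C[C@@H](O[Si](CC)(CC)CC)C(=C)[C@@H]1[C@@H](O[Si](CC)(CC)CC)[C@@](O[Si](CC)(CC)CC)(CO)[C@@H](C)COC(C)=O
F3 | step 25 | C7 aldehyde with 19-acetoxy group | Cl/C=C(\CBr)CC[C@@H](O[Si](C)(C)C(C)(C)C)[C@@]1(C)[C@@H](O[Si](C)(C)C(C)(C)C)C[C@@H](O[Si](CC)(CC)CC)C(=C)[C@@H]1[C@@H](O[Si](CC)(CC)CC)[C@@](O[Si](CC)(CC)CC)(C=O)[C@@H](C)COC(C)=O
F4 | step 25 | 19-O-acetyl derivative of macrocyclic diol 40 | C=C1CC[C@@H](O[Si](C)(C)C(C)(C)C)[C@@]2(C)[C@@H](O[Si](C)(C)C(C)(C)C)C[C@@H](O[Si](CC)(CC)CC)C(=C)[C@@H]2[C@@H](O[Si](CC)(CC)CC)[C@](O[Si](CC)(CC)CC)([C@@H](C)COC(C)=O)[C@@H](O)[C@H]1Cl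
F5 | step 5 | enantiomer of cycloadduct 10 | O=C[C@]1(C)[C@H](O[Si](C)(C)C(C)(C)C)C=C(O[Si](C)(C)C(C)(C)C)[C@H](C[Se]c2ccccc2)[C@H]1C(=O)OC
F6 | step 5 | (4R,5R)-1,3-dimethyl-4,5-diphenylimidazolidine (aminal) of 10 at C2 | CN1[C@H](c2ccccc2)[C@@H](c2ccccc2)N(C)C1[C@@]1(C)[C@@H](O[Si](C)(C)C(C)(C)C)C=C(O[Si](C)(C)C(C)(C)C)[C@@H](C[Se]c2ccccc2)[C@@H]1C(=O)OC
F7 | step 5 | (4R,5R)-1,3-dimethyl-4,5-diphenylimidazolidine (aminal) of F5 at C2 | CN1[C@H](c2ccccc2)[C@@H](c2ccccc2)N(C)C1[C@]1(C)[C@H](O[Si](C)(C)C(C)(C)C)C=C(O[Si](C)(C)C(C)(C)C)[C@H](C[Se]c2ccccc2)[C@H]1C(=O)OC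
F8 | step 10 | C2 ketone from 19 | Cl/C=C(\COCc1ccc(OC)cc1)CCC(=O)[C@@]1(C)[C@@H](O[Si](C)(C)C(C)(C)C)C=C(O[Si](C)(C)C(C)(C)C)[C@@H](C[Se]c2ccccc2)[C@@H]1C(=O)OC
F9 | step 28 | 2,9,12,14-tetraacetate lacking the epoxide oxygen (C11=C20 olefin) | C=C1CC[C@@H](OC(C)=O)[C@@]2(C)[C@@H](OC(C)=O)C[C@@H](OC(C)=O)C(=C)[C@@H]2[C@@H](OC(C)=O)[C@]2(O)[C@@H](C)C(=O)O[C@H]2[C@H]1Cl
A1 | alternative 1 | macrocyclization product: target lacking the epoxide oxygen, 12-O-triethylsilyl | C=C1CC[C@@H](OC(C)=O)[C@@]2(C)[C@@H](OC(C)=O)C[C@@H](O[Si](CC)(CC)CC)C(=C)[C@@H]2[C@@H](OC(C)=O)[C@]2(O)[C@@H](C)C(=O)O[C@H]2[C@H]1Cl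
A2 | alternative 1 | open-chain precursor: C16 allylic bromide, C6 chloroalkene, C7 aldehyde, 8-hydroxy, C19 methyl ester | Cl/C=C(/CBr)CC[C@@H](OC(C)=O)[C@@]1(C)[C@@H](OC(C)=O)C[C@@H](O[Si](CC)(CC)CC)C(=C)[C@@H]1[C@@H](OC(C)=O)[C@@](O)(C=O)[C@@H](C)C(=O)OC
A3 | alternative 2 | six-four-eight tricyclic bis(trimethylsilyloxy)cyclobutane | C1[C@]3(O[Si](C)(C)C)[C@@]2(C)[C@H](O[Si](C)(C)C(C)(C)C)CCC(=O)[C@@H]2[C@]3(O[Si](C)(C)C)C4(OCCO4)C/C=C(C)\C1
A4 | alternative 2 | ring A enone: 4-(tert-butyldimethylsilyloxy)-3-methylcyclohex-2-en-1-one | CC1=CC(=O)CC[C@H]1O[Si](C)(C)C(C)(C)C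
A5 | alternative 2 | eight-membered enediol bis(trimethylsilyl) ether with ethylene ketal and Z-trisubstituted olefin | C[Si](C)(C)OC1=C(O[Si](C)(C)C)C2(OCCO2)C/C=C(C)\CC1
A6 | alternative 3 | ring A-fused (E)-cyclodec-5-en-2-one with C7/C8 acetonide | C1C(=O)[C@@]2(C)[C@@H](O[Si](C)(C)C(C)(C)C)C[C@@H](O[Si](C)(C)C(C)(C)C)C(=C)[C@@H]2[C@@H](O[Si](C)(C)C(C)(C)C)[C@H]3OC(C)(C)O[C@H]3/C=C(C)/C1
A7 | alternative 3 | ring A-fused 2-methyleneoxocane with isopropenyl group on C6 and C7/C8 acetonide | C=C1[C@@]2(C)[C@@H](O[Si](C)(C)C(C)(C)C)C[C@@H](O[Si](C)(C)C(C)(C)C)C(=C)[C@@H]2[C@@H](O[Si](C)(C)C(C)(C)C)[C@H]3OC(C)(C)O[C@H]3C(C(C)=C)O1
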